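The rate constants were chosen freely; the run is a simulation.

If the added ligand were a bystander, the second catalyst would stay as charged and the intermediate would go on to target with a half-life of 3.5 min; this is the view of the first of two chemists disputing these flasks.

    substrate + free catalyst → free catalyst + intermediate (k1 = 1.8 M⁻¹ s⁻¹)
    coupling partner + second catalyst + intermediate → second catalyst + target (k2 = 8.1 M⁻² s⁻¹)
    second catalyst + added ligand ⇌ idle complex (K3 = 570 M⁻¹, k3 = 3.2 M⁻¹ s⁻¹)
    coupling partner → decomposition product (k4 = 2.7 × 10⁻⁶ s⁻¹)

| setting | amber | violet | teal | red |
|---|---|---|---|---|
| substrate | 0.30 M | 0.30 M | 0.30 M | 0.30 M (fed, over 8.00 min) |
| coupling partner | 0.450 M | 0.450 M | 0.450 M | 0.450 M |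
| free catalyst | 3.0 mM | 3.0 mM | 3.0 mM | 3.0 mM |
| second catalyst | 0.90 mM | 0.90 mM | 0.90 mM | 0.90 mM |
| added ligand | 3.4 mM | 3.4 mM | 3.4 mM | 3.4 mM |
| time | 8.0 min |  |  | 8.0 min |
| remark | a closed flask charged with all of it at once and left for 8.0 min | one stirred flow tank at steady state, fed with the mixture as stated, mean residence time 8.0 min | one stirred flow tank at steady state, fed with the mixture as stated, mean residence time 80.0 min | all but substrate at the start; substrate goes in evenly over 8.00 min, the run ends at 8.0 min |

- the stated concentrations are those of everything mixed, before any reaction; amounts are the same in each set-up
- the feed brings no volume worth counting
- run time (amber): 8.0 min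

- the set-up with the highest amount of target at the outlet or at the end, in percent of the substrate put in ("none" if the first two lie within 2 percentage points) (amber / violet / teal / red / none)
- amount of target at the outlet or at the end, in percent of the substrate put in, amber
- amount of target at the outlet or at the end, in percent of the substrate put in, violet
- amount of target at the outlet or at the end, in percent of the substrate put in, teal
- amount of target at the outlet or at the end, in percent of the substrate put in, red

The first chemist sets that half-life beside the half-life of substrate, 2.1 min, treats amber as two first-order steps in series, and expects 58.8% of the substrate charge as target after 8.0 min.

I take the second chemist's side, which looks for what stays nearly constant and freezes it. Free catalyst comes back unchanged from step 1, so substrate keeps its half-life. The second catalyst does not stay as charged in amber, because the ligand binds it within about 1.53 min, a span shorter than the run, and the equilibrium constant times the charged ligand is 1.9. Freezing that equilibrium, and counting the ligand held in the idle complex, leaves a free share of 0.382 of the second catalyst's charge.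

From this comes the quantity I carry: the frozen half-life of the intermediate, 9.23 min, meaning its half-life in step 2 with coupling partner at its charge and second catalyst at its free share, a pseudo-first-order reading of step 2. Amber's run is shorter than this, so I expect it to stop part way, at 30.9%. That figure still holds coupling partner at its charge, though 0.206 of that charge would be used by then. Teal's residence time is about ten times the frozen half-life, so I put teal first. In red the dose waits 4.00 min on average, less than the frozen half-life, so I put red below amber. Violet I leave unreckoned.

The forecast stands on the second chemist's side: “the ligand ties up about 60% of the second catalyst within a minute or two”. It gives 29.6% for amber, a little below my figure, then 26.6% for violet, 72.9% for teal and 12.6% for red, and it names teal best.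

The simulation gives 29.7% for amber, 26.6% for violet, 72.9% for teal and 12.6% for red, so teal leads, and the first chemist's figure stands above amber's result; that view of the second catalyst fits the opening of amber, inside the binding time of about 1.53 min. Teal's tank holds substrate at 0.0371 of its charge and coupling partner at 0.508 of its charge. With that coupling partner the frozen half-life stretches to 18.2 min, and for a tank of 80.0 min this estimates target at 72.5% of the substrate put in.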